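**Retrosynthetic overview**

1. Target ⇒ last bond C-1–C-8 by transannular cationic cyclisation of a tertiary isopropyl carbinol on C-7 of a bicyclo[4.3.1]decane; the carbinol comes from the C-7 ketone and an isopropyl organocerium.
2. C-7 ketone ⇒ one-step formal (4+3) annulation of an achiral, fully substituted acylphloroglucinol carrying a tethered methyl enone: ipso-Michael (C-3–C-11) plus oxidative C-5–C-6 coupling under chiral ammonium hypoiodite catalysis (metal-free; sets C-3, C-5, C-11).
3. Arene ⇒ phlorisobutyrophenone + geranyl bromide + an iodo-enone by two C-alkylations; iodo-enone ⇒ methyl 3,3-dimethylpent-4-enoate + methyl vinyl ketone (reduction, iodination, cross-metathesis).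
4. Ring order: aromatic ring (bought) → cyclopentane and first seven-membered ring together (key step) → the bicyclo[3.3.1]nonane six-membered ring and second seven-membered ring (homoadamantane cage) in the last step.

Numbering used in names: C-1 isobutyryl-bearing carbon, C-2, C-3 spiro carbon, C-4, C-5 geranyl-bearing carbon, C-6 H2, C-7, C-8 (CMe2), C-9 (C=O between C-1 and C-5), C-10 H2 (on C-7), C-11 H (on C-3), C-12 (CMe2), C-13, C-14 (CH2CH2 back to C-3). The target is 1S,3S,5R,7R,11R in this numbering.

The ammonium iodide in step 6 is defined as the antipode that gives the enantiomer drawn.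

Step 1
Reactants: 1 methyl 3,3-dimethylpent-4-enoate
Product: 2 3,3-dimethylpent-4-en-1-ol
Conditions: LiAlH4, Et2O, 0 °C to rt
Reagents that add atoms: none
Why: LiAlH4 reduction of the ester to the primary alcohol; the isolated vinyl group is inert and no stereocenter is formed.

Step 2
Reactants: 2 3,3-dimethylpent-4-en-1-ol
Product: 3 5-iodo-3,3-dimethylpent-1-ene
Conditions: PPh3, I2, imidazole, CH2Cl2, 0 °C to rt
Reagents that add atoms: iodine, I-I
Why: Appel iodination of an unhindered primary alcohol (the quaternary carbon is two atoms away); no stereocenter.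

Step 3
Reactants: 3 5-iodo-3,3-dimethylpent-1-ene; 4 but-3-en-2-one (methyl vinyl ketone)
Product: 5 (E)-7-iodo-5,5-dimethylhept-3-en-2-one
Conditions: second-generation Hoveyda–Grubbs catalyst RuCl2(SIMes)(=CH-C6H4-2-OiPr) (5 mol %), 4 (4 equiv), CH2Cl2, 45 °C
Reagents that add atoms: none
Why: Olefin cross-metathesis between a quaternary-allylic terminal alkene (which does not homodimerise) and an electron-poor enone; the E-enone forms under thermodynamic control and the primary iodide is tolerated.

Step 4
Reactants: 6 2-methyl-1-(2,4,6-trihydroxyphenyl)propan-1-one (phlorisobutyrophenone); 7 geranyl bromide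
Product: 8 1-{3-[(2E)-3,7-dimethylocta-2,6-dien-1-yl]-2,4,6-trihydroxyphenyl}-2-methylpropan-1-one (3-geranylphlorisobutyrophenone)
Conditions: 10 % aq. KOH, 0 °C to rt
Reagents that add atoms: none
Why: Established C-geranylation of an acylphloroglucinol (C-alkylation of the phenolate by an allylic bromide in water); mono-alkylation is controlled by stoichiometry, the E-alkene is retained and no stereocenter is formed.

Step 5
Reactants: 8 3-geranylphlorisobutyrophenone; 5 (E)-7-iodo-5,5-dimethylhept-3-en-2-one
Product: 9 1-{3-geranyl-5-[(4E)-3,3-dimethyl-6-oxohept-4-en-1-yl]-2,4,6-trihydroxyphenyl}-2-methylpropan-1-one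
Conditions: K2CO3, CF3CH2OH, 50 °C
Reagents that add atoms: none
Why: SN2 C-alkylation of the phloroglucinolate at its last free ring carbon, the hydrogen-bonding fluorinated solvent shielding oxygen so that C- beats O-alkylation; 9 is achiral, and any reversible spiro-Michael tautomer converges in step 6.

Step 6
Reactants: 9 1-{3-geranyl-5-[(4E)-3,3-dimethyl-6-oxohept-4-en-1-yl]-2,4,6-trihydroxyphenyl}-2-methylpropan-1-one
Product: 12 tricyclic enol-triketone (bicyclo[4.3.1]decane with C-7 ketone fused to the 12,12-dimethylcyclopentane), via spiro Michael adduct 10 (not isolated), via iodomethyl ketone 11 (not isolated)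
Conditions: homochiral 3,3′-bis[3,5-bis(trifluoromethyl)phenyl] N-spiro bis(binaphthyl)ammonium iodide (10 mol %, enantiomer giving (3R,5R,11R)-12), cumene hydroperoxide (1.1 equiv, slow addition), K2CO3 (0.5 equiv), toluene/t-BuOMe, 0 °C
Reagents that add atoms: none
Why: Proposed new method: enantioselective ammonium hypoiodite-catalysed oxidative (4+3)-type annulation — the chiral ammonium phenoxide of 9 adds C-3 reversibly (5-exo ipso-Michael) to the tethered enone (10), the hypoiodite made in situ from the iodide and the hydroperoxide iodinates the unhindered methyl ketone (11), and the ion-paired dienolate closes irreversibly by C-alkylation at C-5; the chiral cation selects one enantiomer of the equilibrating 10/11 (dynamic kinetic resolution) and the tether is expected to cross the ring face away from the ion-paired C-4 oxygen, so C-10 ends cis to C-2 (sets C-3, C-5, C-11); closest known reactions are the chiral ammonium hypoiodite-catalysed oxidative cyclisation of ketophenols (α-iodination then intramolecular substitution, C–O bond) and the phase-transfer alkylative dearomatization–annulation of acylphloroglucinols.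

Step 7
Reactants: 12 tricyclic enol-triketone
Product: 13 C-7 tertiary carbinol (7-hydroxy-7-isopropyl derivative of 12)
Conditions: iPrMgCl/CeCl3 (3.5 equiv each), THF, −78 to 0 °C; aq. NH4Cl
Reagents that add atoms: isopropylmagnesium chloride, CC(C)[Mg]Cl
Why: Organocerium 1,2-addition to the only reactive ketone (the acidic enol-triketone is masked as its enolate and the C-4 ketone lies between two quaternary carbons); attack on the open exo face gives one carbinol epimer, whose configuration is erased in step 8.

Step 8
Reactants: 13 C-7 tertiary carbinol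
Product: 14 target CNP0313870.1
Conditions: Tf2NH (10 mol %), (CF3)2CHOH/CH2Cl2 1:4, −40 to 0 °C
Reagents that add atoms: none
Why: SN1 ionisation of the tertiary carbinol, 1,2-hydride shift from the isopropyl methine to the exo face of C-7, and transannular C-alkylation of the enol carbon C-1 by the resulting 2-propyl cation (biomimetic type A cationic cyclisation) close the bicyclo[3.3.1]nonane/homoadamantane; the cage fixes C-7 (H exo) and C-1, and the carbinol ionises under conditions too mild to protonate the geranyl alkenes.

**Compound list**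

1 | methyl 3,3-dimethylpent-4-enoate | COC(=O)CC(C)(C)C=C | starting material
2 | 3,3-dimethylpent-4-en-1-ol | OCCC(C)(C)C=C | intermediate
3 | 5-iodo-3,3-dimethylpent-1-ene | ICCC(C)(C)C=C | intermediate
4 | but-3-en-2-one (methyl vinyl ketone) | CC(=O)C=C | starting material
5 | (E)-7-iodo-5,5-dimethylhept-3-en-2-one | CC(=O)/C=C/C(C)(C)CCI | intermediate
6 | 2-methyl-1-(2,4,6-trihydroxyphenyl)propan-1-one (phlorisobutyrophenone) | CC(C)C(=O)c1c(O)cc(O)cc1O | starting material
7 | geranyl bromide, (2E)-1-bromo-3,7-dimethylocta-2,6-diene | CC(C)=CCC/C(C)=C/CBr | starting material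
8 | 3-geranylphlorisobutyrophenone | CC(C)=CCC/C(C)=C/Cc1c(O)cc(O)c(C(=O)C(C)C)c1O | intermediate
9 | achiral aromatic precursor: 3-geranyl-5-[(4E)-3,3-dimethyl-6-oxohept-4-enyl]phlorisobutyrophenone | CC(C)=CCC/C(C)=C/Cc1c(O)c(CCC(C)(C)/C=C/C(C)=O)c(O)c(C(=O)C(C)C)c1O | intermediate
10 | spiro Michael adduct: enolised spiro[4.5]decane-trione, spiro carbon C-3, geranyl on C-5, isobutyryl on C-1, 2-oxopropyl on C-11 cis to C-2 | CC(C)=CCC/C(C)=C/CC1=C(O)C(C(=O)C(C)C)=C(O)[C@@]2(C1=O)CCC(C)(C)[C@H]2CC(C)=O | intermediate
11 | iodomethyl ketone: 10 with the methyl ketone α-iodinated | CC(C)=CCC/C(C)=C/CC1=C(O)C(C(=O)C(C)C)=C(O)[C@@]2(C1=O)CCC(C)(C)[C@H]2CC(=O)CI | intermediate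
12 | tricyclic enol-triketone: bicyclo[4.3.1]decane (bridgeheads C-3 and C-5; bridges C-4=O, C-2(OH)=C-1(isobutyryl)–C-9=O and C-6H2–C-7(=O)–C-10H2–C-11H), cyclopentane fused on C-3/C-11, geranyl on C-5, H-11 on the C-4 side | CC(C)=CCC/C(C)=C/C[C@@]12CC(=O)C[C@@H]3C(C)(C)CC[C@]3(C1=O)C(O)=C(C(=O)C(C)C)C2=O | intermediate
13 | C-7 tertiary carbinol: 12 with C-7 bearing isopropyl (exo) and OH (endo) | CC(C)=CCC/C(C)=C/C[C@@]12C[C@@](O)(C(C)C)C[C@@H]3C(C)(C)CC[C@]3(C1=O)C(O)=C(C(=O)C(C)C)C2=O | intermediate
14 | CNP0313870.1, (1S,3S,5R,7R,11R) in the numbering above | CC(C)=CCC/C(C)=C/C[C@@]12C[C@H]3C[C@@H]4C(C)(C)CC[C@]4(C1=O)C(=O)[C@@](C(=O)C(C)C)(C2=O)C3(C)C | target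

**Step count**

Total steps: 8. Longest linear sequence: 7 (steps 1, 2, 3, 5, 6, 7, 8).

**Three steps most likely to fail, with fallbacks**

Step 6 (the proposed new method). Risks are direct oxidation of the electron-rich ring or of the C-1 enol, iodination at C-10 instead of the methyl group, O- instead of C-alkylation, and low control of the C-11 epimer or of ee. The fallback uses known chemistry, sets out from 9 and comes back at 12. Compound 9 is persilylated (TMSOTf, Et3N, CH2Cl2, −78 °C) to the tetrakis(trimethylsilyl) dienol ether F1. N-Chlorosuccinimide chlorinates the terminal carbon of the 2-silyloxydiene, and aqueous citric acid removes the aryl silyl ethers to give the chloromethyl enone F2. F2 is cyclised by the established phase-transfer alkylative dearomatization–annulation of acylphloroglucinols (Cinchona-alkaloid-derived dimeric ammonium bromide, CsOH·H2O, CH2Cl2, −50 °C). It passes through the spiro chloromethyl ketone F3 by ipso-Michael addition and closes by C-alkylation to 12, with no oxidant present.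

Step 8. Risks are capture of the first-formed C-7 cation by C-1 before the hydride shift (a five-membered ring instead of the cage), O-capture, and acid damage to the geranyl group. The fallback sets out from 12 and comes back at 14, closing the ring by a radical instead of a cation. Wittig olefination of 12 with isopropylidenetriphenylphosphorane (from isopropyltriphenylphosphonium iodide and KN(SiMe3)2, THF) gives the isopropylidene compound F4. Mn(OAc)3·2H2O (trivalent manganese) in ethanol oxidises the enol-triketone to the C-1 radical, which adds to the dimethyl-bearing alkene carbon. The tertiary C-7 radical then takes hydrogen from ethanol on its exo face to give 14.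

Step 5. The risk is O-alkylation or low conversion with an unactivated primary iodide. The fallback sets out from 2 (with 4 and 8) and comes back at 9, replacing the SN2 alkylation by a reductive alkylation. Alcohol 2 is oxidised with Dess–Martin periodinane to 3,3-dimethylpent-4-enal F5. Cross-metathesis of F5 with 4 (same Ru catalyst as in step 3) gives (E)-3,3-dimethyl-6-oxohept-4-enal F6. F6 is joined to 8 by organocatalytic three-component reductive alkylation (L-proline, Hantzsch ester, CH2Cl2, rt): the quinone methide F7 formed by condensation at the free ring carbon is reduced in situ to 9.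

**Further compounds**

F1 | step 6 | tetrakis(trimethylsilyl) dienol ether of 9 | CC(C)=CCC/C(C)=C/Cc1c(O[Si](C)(C)C)c(CCC(C)(C)/C=C/C(=C)O[Si](C)(C)C)c(O[Si](C)(C)C)c(C(=O)C(C)C)c1O[Si](C)(C)C
F2 | step 6 | chloromethyl enone: 9 with the methyl ketone α-chlorinated | CC(C)=CCC/C(C)=C/Cc1c(O)c(CCC(C)(C)/C=C/C(=O)CCl)c(O)c(C(=O)C(C)C)c1O
F3 | step 6 | spiro chloromethyl ketone (chloro analogue of 11) | CC(C)=CCC/C(C)=C/CC1=C(O)C(C(=O)C(C)C)=C(O)[C@@]2(C1=O)CCC(C)(C)[C@H]2CC(=O)CCl
F4 | step 8 | 7-isopropylidene analogue of 12 | CC(C)=CCC/C(C)=C/C[C@@]12CC(=C(C)C)C[C@@H]3C(C)(C)CC[C@]3(C1=O)C(O)=C(C(=O)C(C)C)C2=O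
F5 | step 5 | 3,3-dimethylpent-4-enal | C=CC(C)(C)CC=O
F6 | step 5 | (E)-3,3-dimethyl-6-oxohept-4-enal | CC(=O)/C=C/C(C)(C)CC=O
F7 | step 5 | quinone methide from 8 and F6 | CC(C)=CCC/C(C)=C/CC1=C(O)C(C(=O)C(C)C)=C(O)C(=CCC(C)(C)/C=C/C(C)=O)C1=O
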